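**Plan**

1. Numbering used here: ring A is the phenol ring (C1 OH, C2 O-aryl, C3 H, C4–C6 Br); ring B is the dibromophenoxy ring (C1′ O, C2′ and C4′ Br).
2. The retrosynthesis first removes the three bromines that electrophilic substitution can place last (C4–Br and C6–Br, para and ortho to the hydroxyl; C4′–Br, para to the ether oxygen) and masks the hydroxyl as a methyl ether.
3. The remaining ether is then cut at two bonds of ring B at once, O–C1′ and C2′–Br: oxygen and bromine sit on neighbouring carbons, the pattern left when a nucleophile and an electrophile add across the triple bond of benzyne.
4. Forward: 4-bromo-2-methoxyphenol, which already holds C5–Br, is converted to its dry cesium salt, joined with benzyne and a bromine donor in one three-component step, demethylated and tribrominated.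
5. No ring is formed at any stage (ring A is bought, ring B comes from the aryne precursor), and the target has no stereocentre, so there is no stereochemistry to set.

Key step: step 2

Remark: the target is achiral (no stereocentre, freely rotating diaryl ether axis), so the call for a single enantiomer is met without any stereocontrol.

**Route**

Step 1
Reactants: 1 4-bromo-2-methoxyphenol
Product: 2 cesium 4-bromo-2-methoxyphenolate
Conditions: CsOH·H2O (1.0 equiv), MeOH, rt; evaporate; PhMe azeotrope (3×); 80 °C, high vacuum; store under Ar
Reagents that add atoms: cesium hydroxide monohydrate, O.[OH-].[Cs+]
Why: Simple acid–base salt formation, in which hydroxide should deprotonate the phenol completely and azeotropic drying should remove water and methanol so that no proton donor enters step 2.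

Step 2
Reactants: 2 cesium 4-bromo-2-methoxyphenolate; 3 2-(trimethylsilyl)phenyl trifluoromethanesulfonate; 4 bromopentafluorobenzene
Product: 7 4-bromo-1-(2-bromophenoxy)-2-methoxybenzene, via benzyne 5 (not isolated), via 2-aryloxyphenylcesium 6 (not isolated)
Conditions: 3 (1.5 equiv, syringe pump), 4 (5 equiv), CsF (3 equiv), 18-crown-6 (3 equiv), DME, 0 °C → rt, Ar; then H2O
Reagents that add atoms: none
Why: Proposed new method: fluoride attacks the silicon of 3 and triflate departs to release benzyne 5, the phenoxide oxygen of 2 adds to the strained triple bond to form O–C1′ and the ortho aryl anion 6, and 6 attacks the bromine of 4 halophilically (driven by release of the stabilised pentafluorophenyl anion) to form C2′–Br. The closest known reaction types are the three-component bromothiolation of silylaryl-triflate arynes with a sulfur nucleophile and bromopentafluorobenzene, and the fluoride-induced O-arylation of phenols by arynes; pairing an oxygen nucleophile with the bromine donor is the untested part. No ring closes and no stereocentre is formed. Benzyne is symmetric, so no regiochemical question arises, and the bromine para to the phenoxide oxygen is carried through unchanged to become C5–Br of ring A. The step needs chemoselectivity: bromine transfer to 6 must outrun protonation, and O-addition to the aryne must outrun C-arylation and nucleophilic aromatic substitution of the phenoxide on 4. This should be secured by the dry preformed salt in an aprotic ether solvent, the blocked para position, the fivefold excess of 4 and slow release of the aryne at low temperature.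

Step 3
Reactants: 7 4-bromo-1-(2-bromophenoxy)-2-methoxybenzene
Product: 8 5-bromo-2-(2-bromophenoxy)phenol
Conditions: BBr3 (2 equiv), CH2Cl2, −78 °C → rt; then H2O
Reagents that add atoms: none
Why: Lewis-acid cleavage of an aryl methyl ether (BBr3 demethylation), in which boron binds the methoxy oxygen and bromide removes the methyl group by SN2, while the diaryl ether bond and the aryl bromides should stay untouched.

Step 4
Reactants: 8 5-bromo-2-(2-bromophenoxy)phenol
Product: 9 2,3,4-tribromo-6-(2,4-dibromophenoxy)phenol (= 4,5,6-tribromo-2-(2,4-dibromophenoxy)phenol)
Conditions: Br2 (3.1 equiv), AcOH, rt then 60 °C; aq. NaHSO3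
Reagents that add atoms: bromine, BrBr
Why: Electrophilic aromatic bromination, in which the free hydroxyl should direct the first two bromines to its open para (C4) and ortho (C6) positions and the third should enter ring B para to the ether oxygen (C4′), favoured over ortho C6′ as usual for aryl ethers and over C3 of the by then tribrominated ring A.

**Compound list**

1 | 4-bromo-2-methoxyphenol | COc1cc(Br)ccc1O | starting material
2 | cesium 4-bromo-2-methoxyphenolate | COc1cc(Br)ccc1[O-].[Cs+] | intermediate
3 | 2-(trimethylsilyl)phenyl trifluoromethanesulfonate | C[Si](C)(C)c1ccccc1OS(=O)(=O)C(F)(F)F | starting material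
4 | bromopentafluorobenzene | Fc1c(F)c(F)c(Br)c(F)c1F | starting material
5 | benzyne (cyclohexa-1,3-dien-5-yne) | C1#CC=CC=C1 | intermediate
6 | [2-(4-bromo-2-methoxyphenoxy)phenyl]cesium | COc1cc(Br)ccc1Oc1cccc[c-]1.[Cs+] | intermediate
7 | 4-bromo-1-(2-bromophenoxy)-2-methoxybenzene | COc1cc(Br)ccc1Oc1ccccc1Br | intermediate
8 | 5-bromo-2-(2-bromophenoxy)phenol | Oc1cc(Br)ccc1Oc1ccccc1Br | intermediate
9 | 2,3,4-tribromo-6-(2,4-dibromophenoxy)phenol | Oc1c(Oc2ccc(Br)cc2Br)cc(Br)c(Br)c1Br | target

**Step count**

Total steps: 4. Longest linear sequence: 4 steps (1 → 2 → 7 → 8 → 9).

**Steps most likely to fail**

Step 2 (proposed new method). Several processes may compete with the intended path: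
- The aryl anion may be protonated before it meets the bromine donor.
- The phenoxide may be consumed by nucleophilic aromatic substitution on the perfluoroarene.
- The pentafluorophenyl anion may add to the aryne and start a carbobromination chain that drains it.
- The phenoxide may add through its free ortho carbon.

The fallback uses known chemistry only and sets out from phenol 1. 1-Bromo-2-iodobenzene would be oxidised with mCPBA and TsOH·H2O in MeCN and then treated with 1,3,5-trimethoxybenzene to give (2-bromophenyl)(2,4,6-trimethoxyphenyl)iodonium 4-methylbenzenesulfonate F1. Heating F1 with 1 and K2CO3 in toluene at 55 °C should transfer the 2-bromophenyl group to the phenol oxygen by ligand coupling at iodine(III), with the trimethoxyphenyl group as the non-transferred ligand. This metal-free O-arylation leaves all aryl bromides untouched and returns to the route at 7. The C2′–Br is then bought with the aryl iodide and not made in the coupling.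

Step 4. The third bromination, on ring B, is much slower than the two on the phenol ring. The reaction may therefore stall after two bromines, and forcing it may overbrominate (ring A C3 or ring B C6′) or oxidise the phenol. The fallback sets out from methyl ether 7 and stages the brominations around the protecting group. In 7 only two positions are strongly activated (para to the methoxy group on ring A, para to the ether oxygen on ring B), and a Lewis acid can be used without a free phenol. Br2 (2.1 equiv) with catalytic FeBr3 in CH2Cl2 at 0 °C to rt should give 1,2-dibromo-4-(2,4-dibromophenoxy)-5-methoxybenzene F2. BBr3 in CH2Cl2 should then give 4,5-dibromo-2-(2,4-dibromophenoxy)phenol F3. One equivalent of Br2 in AcOH at rt should brominate the single open position ortho to the hydroxyl, and the route is rejoined at 9.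

Step 1. The hygroscopic, electron-rich cesium phenoxide may be dried incompletely or oxidised in air, and any proton source carried forward quenches the aryl anion in step 2. The fallback sets out from 1 and avoids a hydroxide base altogether. Silylation with hexamethyldisilazane (neat, 110 °C, then distillation) should give (4-bromo-2-methoxyphenoxy)trimethylsilane F4. F4 would be charged into the key-step flask, where CsF in DME cleaves the O–Si bond and releases anhydrous 2 in situ, and the route is rejoined at 2.

**Further compounds**

F1 | step 2 | (2-bromophenyl)(2,4,6-trimethoxyphenyl)iodonium 4-methylbenzenesulfonate | COc1cc(OC)c([I+]c2ccccc2Br)c(OC)c1.Cc1ccc(cc1)S(=O)(=O)[O-]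
F2 | step 4 | 1,2-dibromo-4-(2,4-dibromophenoxy)-5-methoxybenzene | COc1cc(Br)c(Br)cc1Oc1ccc(Br)cc1Br
F3 | step 4 | 4,5-dibromo-2-(2,4-dibromophenoxy)phenol | Oc1cc(Br)c(Br)cc1Oc1ccc(Br)cc1Br
F4 | step 1 | (4-bromo-2-methoxyphenoxy)trimethylsilane | COc1cc(Br)ccc1O[Si](C)(C)C
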